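## Retrosynthetic overview

1. Target ⇐ desilylation and double oxidation of a diol made by α-selective, geometry-retaining addition of a (Z)-allylbarium (fragment C, aryl arm) to a lactol that already carries the C5 enone arm.
2. Lactol ⇐ lactone formed when an (E)-vinyllithium (fragment B) adds to the cyclopentane aldehyde ester (fragment A).
3. Fragment A ⇐ ozonolysis of an enantioenriched silyl enol ether of meso cis-1,5-dimethylbicyclo[3.3.0]octan-3-one (chiral lithium amide desymmetrisation); one five-membered ring is sacrificed, the other is the target's cyclopentane.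
4. Bicycle ⇐ Weiss–Cook condensation of biacetyl with dimethyl 3-oxopentanedioate: the first five-membered ring closes by intramolecular aldol, the second by intramolecular Michael addition, and the cis fusion fixes the cis-dimethyl quaternary pair. No other ring is built; the arene is bought.
5. Fragment C ⇐ Still–Gennari (Z)-olefination of an arylacetaldehyde from 2-allyl-6-methylphenol; fragment B ⇐ hydrozirconation–iodination of silylated 2-methylbut-3-yn-2-ol.

Assumption: lithium (R,R)-bis(1-phenylethyl)amide is assumed to give the (1R,5S)-enol ether drawn in step 6; if the opposite enol ether forms, the (S,S)-amide is used and nothing else changes.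

Abbreviations: TBS = tert-butyldimethylsilyl, TES = triethylsilyl.

## Route

**Fragment A (cyclopentane core)**

Step 1
Reactants: 1 biacetyl (butane-2,3-dione); 2 dimethyl 3-oxopentanedioate (2 equiv)
Product: 5 tetramethyl cis-3,7-dihydroxy-1,5-dimethylbicyclo[3.3.0]octa-2,6-diene-2,4,6,8-tetracarboxylate, via cyclopentenone 3 (not isolated), via Michael adduct 4 (not isolated)
Conditions: aq. NaHCO3 (pH 8.3), H2O, rt, 24 h; precipitate filtered
Reagents that add atoms: none
Why: Weiss–Cook condensation, in which aldol addition of 2 to 1 and an intramolecular aldol close the first five-membered ring (3 after loss of water), a second molecule of 2 adds in Michael fashion (4 after loss of water) and an intramolecular Michael addition closes the second ring, the obligatory cis fusion of the bicyclo[3.3.0]octane placing the two methyl-bearing quaternary carbons cis.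

Step 2
Reactants: 5 tetraester
Product: 6 cis-1,5-dimethylbicyclo[3.3.0]octane-3,7-dione (meso)
Conditions: 1 M HCl, AcOH, reflux, 3 h
Reagents that add atoms: none
Why: Acid hydrolysis of the four β-keto ester groups and fourfold decarboxylation give the meso diketone without touching the quaternary carbons.

Step 3
Reactants: 6 meso diketone
Product: 7 cis-7,7-(ethylenedioxy)-1,5-dimethylbicyclo[3.3.0]octan-3-one (meso)
Conditions: HOCH2CH2OH (1.0 equiv), p-TsOH (cat.), benzene, reflux, Dean–Stark; unreacted 6 recycled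
Reagents that add atoms: ethane-1,2-diol, OCCO
Why: Acid-catalysed ketalisation with one equivalent of diol protects one of the two equivalent ketones statistically, so that the other can be removed.

Step 4
Reactants: 7 mono-ketal
Product: 9 cis-3,3-(ethylenedioxy)-1,5-dimethylbicyclo[3.3.0]octane, via hydrazone 8 (not isolated)
Conditions: N2H4·H2O, KOH, diethylene glycol, 130 °C then 200 °C
Reagents that add atoms: none
Why: Wolff–Kishner reduction (Huang-Minlon procedure) converts the free ketone through its hydrazone into CH2, the ketal being inert to hot alkali.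

Step 5
Reactants: 9 ketal
Product: 10 cis-1,5-dimethylbicyclo[3.3.0]octan-3-one (meso)
Conditions: 1 M HCl, THF, rt
Reagents that add atoms: water, O
Why: Acid-catalysed ketal hydrolysis returns the single ketone of the meso bicycle.

Step 6
Reactants: 10 meso ketone
Product: 12 (1R,5S)-1,5-dimethyl-3-(trimethylsilyloxy)bicyclo[3.3.0]oct-2-ene, via lithium enolate 11 (not isolated)
Conditions: (R,R)-bis(1-phenylethyl)amine, n-BuLi, LiCl, THF, −78 °C; then TMSCl and 10, −100 °C (internal quench)
Reagents that add atoms: chlorotrimethylsilane, C[Si](C)(C)Cl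
Why: Enantiotopos-selective deprotonation of a meso ketone by a chiral lithium amide (Simpkins–Koga desymmetrisation) with in-situ silylation distinguishes the two α-methylene groups and thereby fixes the absolute configuration of both quaternary stereocentres, whose cis relationship was set in step 1.

Step 7
Reactants: 12 silyl enol ether
Product: 13 2-[(1S,2S)-2-formyl-1,2-dimethylcyclopentyl]acetic acid
Conditions: O3, CH2Cl2/MeOH, −78 °C; then Me2S, −78 °C → rt
Reagents that add atoms: ozone, [O-][O+]=O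
Why: Ozonolysis of the electron-rich enol ether cleaves the sacrificial ring so that the CH= carbon becomes the aldehyde on one quaternary carbon and the silyloxy carbon the acetic acid arm on the other, with no stereocentre involved.

Step 8
Reactants: 13 aldehyde acid
Product: 14 methyl 2-[(1S,2S)-2-formyl-1,2-dimethylcyclopentyl]acetate (fragment A)
Conditions: MeI, K2CO3, DMF, rt
Reagents that add atoms: iodomethane, CI
Why: SN2 O-methylation of the carboxylate, the aldehyde having no α-hydrogen and therefore neither epimerising nor condensing.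

**Fragment B (enone arm)**

Step 9
Reactants: 15 2-methylbut-3-yn-2-ol
Product: 16 triethyl[(2-methylbut-3-yn-2-yl)oxy]silane
Conditions: Et3SiOTf, 2,6-lutidine, CH2Cl2, 0 °C
Reagents that add atoms: triethylsilyl trifluoromethanesulfonate, CC[Si](CC)(CC)OS(=O)(=O)C(F)(F)F
Why: Silyl triflate silylation of the tertiary alcohol gives an ether that survives organolithium, hydride and oxidation steps and leaves with fluoride at the end.

Step 10
Reactants: 16 silyl ether
Product: 18 triethyl{[(3E)-4-iodo-2-methylbut-3-en-2-yl]oxy}silane (fragment B), via vinylzirconocene 17 (not isolated)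
Conditions: Cp2Zr(H)Cl, THF, rt; then I2, 0 °C
Reagents that add atoms: iodine, II
Why: Hydrozirconation adds Zr–H syn across the terminal alkyne with zirconium on the terminal carbon and iodinolysis proceeds with retention, giving the (E)-vinyl iodide.

**Union of A and B**

Step 11
Reactants: 18 vinyl iodide; 14 aldehyde ester
Product: 21 (4aS,7aS)-4a,7a-dimethyl-1-[(1E)-3-methyl-3-(triethylsilyloxy)but-1-en-1-yl]hexahydrocyclopenta[c]pyran-3(1H)-one (lactone; both C1 epimers), via vinyllithium 19 (not isolated), via lithium alkoxide 20 (not isolated)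
Conditions: 18, t-BuLi (2.0 equiv), Et2O, −78 °C; then 14 (1.0 equiv), −78 → 0 °C; H2O
Reagents that add atoms: none
Why: Iodine–lithium exchange with retention of the (E)-geometry and 1,2-addition to the non-enolisable aldehyde (faster than attack on the ester) give an alkoxide that lactonises onto the cis-disposed ester, the new carbinol centre being formed unselectively and oxidised away in step 21.

Step 12
Reactants: 21 lactone
Product: 22 (4aS,7aS)-4a,7a-dimethyl-1-[(1E)-3-methyl-3-(triethylsilyloxy)but-1-en-1-yl]octahydrocyclopenta[c]pyran-3-ol (lactol; epimer mixture)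
Conditions: i-Bu2AlH (1.1 equiv), CH2Cl2, −78 °C; aq. potassium sodium tartrate
Reagents that add atoms: none
Why: Partial hydride reduction of the δ-lactone stops at the aluminium lactolate at −78 °C and brings the C1 arm to the aldehyde oxidation level.

**Fragment C (aryl arm)**

Step 13
Reactants: 23 2-allyl-6-methylphenol
Product: 24 2-methyl-6-(prop-2-en-1-yl)cyclohexa-2,5-diene-1,4-dione
Conditions: Co(salen) [N,N'-bis(salicylidene)ethylenediaminocobalt] (10 mol %), O2 (1 atm), DMF, rt
Reagents that add atoms: dioxygen, O=O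
Why: Cobalt–salen-catalysed aerobic oxidation of a 2,6-disubstituted phenol gives the para-quinone because both ortho positions are blocked.

Step 14
Reactants: 24 quinone
Product: 25 2-methyl-6-(prop-2-en-1-yl)benzene-1,4-diol
Conditions: Na2S2O4, EtOAc/H2O, rt
Reagents that add atoms: none
Why: Dithionite reduction of the quinone gives the hydroquinone with the substitution pattern of the target arene.

Step 15
Reactants: 25 hydroquinone
Product: 26 1,4-bis(TBS-oxy)-2-methyl-6-(prop-2-en-1-yl)benzene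
Conditions: TBSCl, imidazole, DMF, rt → 40 °C
Reagents that add atoms: tert-butylchlorodimethylsilane, CC(C)(C)[Si](C)(C)Cl
Why: Silylation of both phenols gives ethers that tolerate base, hydride and organometallic steps and are removed by fluoride without acid.

Step 16
Reactants: 26 allyl arene
Product: 27 2-[2,5-bis(TBS-oxy)-3-methylphenyl]acetaldehyde
Conditions: OsO4 (2 mol %), NaIO4, 2,6-lutidine, dioxane/H2O, rt
Reagents that add atoms: osmium tetroxide, O=[Os](=O)(=O)=O; sodium periodate, [Na+].[O-]I(=O)(=O)=O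
Why: Lemieux–Johnson cleavage (dihydroxylation, then periodate scission) cuts the terminal alkene to the aldehyde and spares the electron-rich arene that ozone would attack.

Step 17
Reactants: 27 arylacetaldehyde; 28 ethyl 2-[bis(2,2,2-trifluoroethoxy)phosphoryl]propanoate
Product: 29 ethyl (2Z)-4-[2,5-bis(TBS-oxy)-3-methylphenyl]-2-methylbut-2-enoate
Conditions: KN(SiMe3)2, 18-crown-6, THF, −78 °C
Reagents that add atoms: none
Why: Still–Gennari olefination, in which fast irreversible elimination from the kinetic adduct of the electron-poor phosphonate gives the (Z)-trisubstituted enoate and so sets the side-chain olefin geometry of the target.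

Step 18
Reactants: 29 (Z)-enoate
Product: 30 (2Z)-4-[2,5-bis(TBS-oxy)-3-methylphenyl]-2-methylbut-2-en-1-ol
Conditions: i-Bu2AlH (2.5 equiv), CH2Cl2, −78 °C
Reagents that add atoms: none
Why: 1,2-Reduction of the unsaturated ester gives the allylic alcohol without touching the olefin geometry or the aryl silyl ethers.

Step 19
Reactants: 30 (Z)-allylic alcohol
Product: 32 (2Z)-4-[2,5-bis(TBS-oxy)-3-methylphenyl]-1-chloro-2-methylbut-2-ene (fragment C), via mesylate 31 (not isolated)
Conditions: MsCl, 2,4,6-collidine, LiCl, DMF, 0 °C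
Reagents that add atoms: lithium chloride, [Li+].[Cl-]
Why: Collington–Meyers chlorination, in which the mesylate formed in situ is displaced by chloride in an SN2 reaction at the primary carbon, without allylic transposition or loss of the (Z)-geometry.

**Union with C and endgame**

Step 20
Reactants: 32 (Z)-allylic chloride (1.8 equiv); 22 lactol
Product: 35 (2E)-1-{(1S,2S)-2-[(4Z)-6-[2,5-bis(TBS-oxy)-3-methylphenyl]-2-hydroxy-4-methylhex-4-en-1-yl]-1,2-dimethylcyclopentyl}-4-methyl-4-(triethylsilyloxy)pent-2-en-1-ol (carbinol epimers), via allylbarium chloride 33 (not isolated), via aldehyde alkoxide 34 (not isolated)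
Conditions: BaI2, lithium biphenylide (2 equiv per Ba), THF, rt; 32, −78 °C; then 22 pretreated with n-BuLi (1.0 equiv, THF, −78 °C); −78 °C, 2 h; H2O
Reagents that add atoms: none
Why: Yamamoto allylbarium addition, in which the allylic barium reagent made at −78 °C attacks the aldehyde (ring-opened lactolate) at its unsubstituted α-carbon with retention of the (Z)-olefin to give the linear homoallylic alcohol, the new carbinol centre being unselective and removed in step 21.

Step 21
Reactants: 35 diol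
Product: 36 (2E)-1-{(1S,2S)-2-[(4Z)-6-[2,5-bis(TBS-oxy)-3-methylphenyl]-4-methyl-2-oxohex-4-en-1-yl]-1,2-dimethylcyclopentyl}-4-methyl-4-(triethylsilyloxy)pent-2-en-1-one
Conditions: Dess–Martin periodinane (3 equiv), NaHCO3, CH2Cl2, 0 °C → rt
Reagents that add atoms: none
Why: Dess–Martin oxidation converts both secondary carbinols in one operation into the (E)-enone and the non-conjugated β,γ-unsaturated ketone under buffered conditions that do not move the (Z)-double bond.

Step 22
Reactants: 36 diketone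
Product: 37 (2E)-1-{(1S,2S)-2-[(4Z)-6-(2,5-dihydroxy-3-methylphenyl)-4-methyl-2-oxohex-4-en-1-yl]-1,2-dimethylcyclopentyl}-4-hydroxy-4-methylpent-2-en-1-one (target)
Conditions: Bu4NF/AcOH (1:1, 4 equiv), THF, 0 °C → rt, under argon
Reagents that add atoms: none
Why: Fluoride-mediated desilylation buffered with acetic acid frees both phenols and the tertiary alcohol without base-induced conjugation of the β,γ-enone or oxidation of the hydroquinone.

## Compound list

1 | biacetyl (butane-2,3-dione) | CC(=O)C(C)=O | starting material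
2 | dimethyl 3-oxopentanedioate | COC(=O)CC(=O)CC(=O)OC | starting material
3 | dimethyl 3-hydroxy-2,3-dimethyl-5-oxocyclopent-1-ene-1,4-dicarboxylate (racemic) | COC(=O)C1=C(C)C(C)(O)C(C(=O)OC)C1=O | intermediate
4 | dimethyl 5-(1,5-dimethoxy-1,3,5-trioxopentan-2-yl)-4,5-dimethyl-2-oxocyclopent-3-ene-1,3-dicarboxylate (racemic) | COC(=O)CC(=O)C(C(=O)OC)C1(C)C(C)=C(C(=O)OC)C(=O)C1C(=O)OC | intermediate
5 | tetramethyl cis-3,7-dihydroxy-1,5-dimethylbicyclo[3.3.0]octa-2,6-diene-2,4,6,8-tetracarboxylate (C4/C8 epimers) | OC1=C(C(=O)OC)[C@]2(C)C(C(=O)OC)C(O)=C(C(=O)OC)[C@]2(C)C1C(=O)OC | intermediate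
6 | cis-1,5-dimethylbicyclo[3.3.0]octane-3,7-dione (meso) | O=C1C[C@]2(C)CC(=O)C[C@]2(C)C1 | intermediate
7 | cis-7,7-(ethylenedioxy)-1,5-dimethylbicyclo[3.3.0]octan-3-one (meso) | O=C1C[C@]2(C)CC3(OCCO3)C[C@]2(C)C1 | intermediate
8 | hydrazone of 7 | NN=C1C[C@]2(C)CC3(OCCO3)C[C@]2(C)C1 | intermediate
9 | cis-3,3-(ethylenedioxy)-1,5-dimethylbicyclo[3.3.0]octane (meso) | C1C[C@]2(C)CC3(OCCO3)C[C@]2(C)C1 | intermediate
10 | cis-1,5-dimethylbicyclo[3.3.0]octan-3-one (meso) | O=C1C[C@]2(C)CCC[C@]2(C)C1 | intermediate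
11 | lithium (1R,5S)-1,5-dimethylbicyclo[3.3.0]oct-2-en-3-olate | [Li+].[O-]C1=C[C@@]2(C)CCC[C@@]2(C)C1 | intermediate
12 | (1R,5S)-1,5-dimethyl-3-(trimethylsilyloxy)bicyclo[3.3.0]oct-2-ene | C[Si](C)(C)OC1=C[C@@]2(C)CCC[C@@]2(C)C1 | intermediate
13 | 2-[(1S,2S)-2-formyl-1,2-dimethylcyclopentyl]acetic acid | OC(=O)C[C@]1(C)CCC[C@]1(C)C=O | intermediate
14 | methyl 2-[(1S,2S)-2-formyl-1,2-dimethylcyclopentyl]acetate | COC(=O)C[C@]1(C)CCC[C@]1(C)C=O | intermediate
15 | 2-methylbut-3-yn-2-ol | CC(C)(O)C#C | starting material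
16 | triethyl[(2-methylbut-3-yn-2-yl)oxy]silane | CC[Si](CC)(CC)OC(C)(C)C#C | intermediate
17 | chlorobis(cyclopentadienyl)[(1E)-3-methyl-3-(triethylsilyloxy)but-1-en-1-yl]zirconium | CC[Si](CC)(CC)OC(C)(C)/C=C/[Zr+2]Cl.c1cc[cH-]c1.c1cc[cH-]c1 | intermediate
18 | triethyl{[(3E)-4-iodo-2-methylbut-3-en-2-yl]oxy}silane | CC[Si](CC)(CC)OC(C)(C)/C=C/I | intermediate
19 | [(1E)-3-methyl-3-(triethylsilyloxy)but-1-en-1-yl]lithium | CC[Si](CC)(CC)OC(C)(C)/C=C/[Li] | intermediate
20 | lithium alkoxide of methyl 2-{(1S,2S)-2-[(2E)-1-hydroxy-4-methyl-4-(triethylsilyloxy)pent-2-en-1-yl]-1,2-dimethylcyclopentyl}acetate (carbinol epimers) | COC(=O)C[C@]1(C)CCC[C@]1(C)C([O-])/C=C/C(C)(C)O[Si](CC)(CC)CC.[Li+] | intermediate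
21 | (4aS,7aS)-4a,7a-dimethyl-1-[(1E)-3-methyl-3-(triethylsilyloxy)but-1-en-1-yl]hexahydrocyclopenta[c]pyran-3(1H)-one (C1 epimers) | O=C1C[C@]2(C)CCC[C@]2(C)C(/C=C/C(C)(C)O[Si](CC)(CC)CC)O1 | intermediate
22 | (4aS,7aS)-4a,7a-dimethyl-1-[(1E)-3-methyl-3-(triethylsilyloxy)but-1-en-1-yl]octahydrocyclopenta[c]pyran-3-ol (epimer mixture) | OC1C[C@]2(C)CCC[C@]2(C)C(/C=C/C(C)(C)O[Si](CC)(CC)CC)O1 | intermediate
23 | 2-allyl-6-methylphenol | C=CCc1cccc(C)c1O | starting material
24 | 2-methyl-6-(prop-2-en-1-yl)cyclohexa-2,5-diene-1,4-dione | C=CCC1=CC(=O)C=C(C)C1=O | intermediate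
25 | 2-methyl-6-(prop-2-en-1-yl)benzene-1,4-diol | C=CCc1cc(O)cc(C)c1O | intermediate
26 | 1,4-bis[(tert-butyldimethylsilyl)oxy]-2-methyl-6-(prop-2-en-1-yl)benzene | C=CCc1cc(O[Si](C)(C)C(C)(C)C)cc(C)c1O[Si](C)(C)C(C)(C)C | intermediate
27 | 2-{2,5-bis[(tert-butyldimethylsilyl)oxy]-3-methylphenyl}acetaldehyde | O=CCc1cc(O[Si](C)(C)C(C)(C)C)cc(C)c1O[Si](C)(C)C(C)(C)C | intermediate
28 | ethyl 2-[bis(2,2,2-trifluoroethoxy)phosphoryl]propanoate | CCOC(=O)C(C)P(=O)(OCC(F)(F)F)OCC(F)(F)F | starting material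
29 | ethyl (2Z)-4-{2,5-bis[(tert-butyldimethylsilyl)oxy]-3-methylphenyl}-2-methylbut-2-enoate | C/C(=C/Cc1cc(O[Si](C)(C)C(C)(C)C)cc(C)c1O[Si](C)(C)C(C)(C)C)C(=O)OCC | intermediate
30 | (2Z)-4-{2,5-bis[(tert-butyldimethylsilyl)oxy]-3-methylphenyl}-2-methylbut-2-en-1-ol | C/C(=C/Cc1cc(O[Si](C)(C)C(C)(C)C)cc(C)c1O[Si](C)(C)C(C)(C)C)CO | intermediate
31 | (2Z)-4-{2,5-bis[(tert-butyldimethylsilyl)oxy]-3-methylphenyl}-2-methylbut-2-en-1-yl methanesulfonate | C/C(=C/Cc1cc(O[Si](C)(C)C(C)(C)C)cc(C)c1O[Si](C)(C)C(C)(C)C)COS(C)(=O)=O | intermediate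
32 | (2Z)-4-{2,5-bis[(tert-butyldimethylsilyl)oxy]-3-methylphenyl}-1-chloro-2-methylbut-2-ene | C/C(=C/Cc1cc(O[Si](C)(C)C(C)(C)C)cc(C)c1O[Si](C)(C)C(C)(C)C)CCl | intermediate
33 | [(2Z)-4-{2,5-bis[(tert-butyldimethylsilyl)oxy]-3-methylphenyl}-2-methylbut-2-en-1-yl]barium chloride | C/C(=C/Cc1cc(O[Si](C)(C)C(C)(C)C)cc(C)c1O[Si](C)(C)C(C)(C)C)C[Ba]Cl | intermediate
34 | lithium (2E)-1-[(1S,2S)-1,2-dimethyl-2-(2-oxoethyl)cyclopentyl]-4-methyl-4-(triethylsilyloxy)pent-2-en-1-olate (ring-opened form of deprotonated 22) | O=CC[C@]1(C)CCC[C@]1(C)C([O-])/C=C/C(C)(C)O[Si](CC)(CC)CC.[Li+] | intermediate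
35 | (2E)-1-{(1S,2S)-2-[(4Z)-6-{2,5-bis[(tert-butyldimethylsilyl)oxy]-3-methylphenyl}-2-hydroxy-4-methylhex-4-en-1-yl]-1,2-dimethylcyclopentyl}-4-methyl-4-(triethylsilyloxy)pent-2-en-1-ol (carbinol epimers) | C/C(=C/Cc1cc(O[Si](C)(C)C(C)(C)C)cc(C)c1O[Si](C)(C)C(C)(C)C)CC(O)C[C@]1(C)CCC[C@]1(C)C(O)/C=C/C(C)(C)O[Si](CC)(CC)CC | intermediate
36 | (2E)-1-{(1S,2S)-2-[(4Z)-6-{2,5-bis[(tert-butyldimethylsilyl)oxy]-3-methylphenyl}-4-methyl-2-oxohex-4-en-1-yl]-1,2-dimethylcyclopentyl}-4-methyl-4-(triethylsilyloxy)pent-2-en-1-one | C/C(=C/Cc1cc(O[Si](C)(C)C(C)(C)C)cc(C)c1O[Si](C)(C)C(C)(C)C)CC(=O)C[C@]1(C)CCC[C@]1(C)C(=O)/C=C/C(C)(C)O[Si](CC)(CC)CC | intermediate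
37 | (2E)-1-{(1S,2S)-2-[(4Z)-6-(2,5-dihydroxy-3-methylphenyl)-4-methyl-2-oxohex-4-en-1-yl]-1,2-dimethylcyclopentyl}-4-hydroxy-4-methylpent-2-en-1-one | C/C(=C/Cc1cc(O)cc(C)c1O)CC(=O)C[C@]1(C)CCC[C@]1(C)C(=O)/C=C/C(C)(C)O | target

## Step count and risks

Total steps: 22.
Longest linear sequence: 13 steps (steps 1–8, 11, 12, 20, 21, 22). The branches are steps 9–10 (fragment B) and steps 13–19 (fragment C).

The three steps most likely to fail:

**Step 6** (enantioselectivity and sense of the desymmetrising deprotonation on the angularly methylated ketone). Fallback: a biocatalytic Baeyer–Villiger desymmetrisation replaces the chiral base. It sets out from meso ketone 10. A Baeyer–Villiger monooxygenase (whole cells expressing cyclohexanone or cyclopentanone monooxygenase, O2, glucose, buffer, 25 °C; the enzyme giving the needed antipode is chosen) inserts oxygen on one enantiotopic side to give the bicyclic lactone F1. Ring opening and esterification in one pot (KOH, MeOH/H2O; then MeI, DMF) give the hydroxy ester F2. Dess–Martin oxidation of its neopentyl alcohol comes back to the route at aldehyde ester 14.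

**Step 17** (the arylacetaldehyde enolises easily, and the Z/E ratio decides the purity of the side-chain olefin). Fallback: the (Z)-olefin is built by Still's Wittig reaction of an α-alkoxy ketone, with the aldehyde-derived carbon as the ylide component. It sets out from aldehyde 27. NaBH4 (MeOH, 0 °C) gives the arylethanol F3, I2/PPh3/imidazole gives the iodide F4, and PPh3 (MeCN, reflux) gives the phosphonium iodide F5. Wittig reaction of F5 (NaN(SiMe3)2, THF, −78 °C) with 1-(tetrahydro-2H-pyran-2-yloxy)propan-2-one gives the (Z)-allylic tetrahydropyranyl ether F6, the alkoxymethyl group ending cis to the ylide-derived chain. PPTS in MeOH removes the acetal and comes back to the route at allylic alcohol 30.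

**Step 20** (formation of the allylbarium and its α-selective addition to a lactol-derived aldehyde at −78 °C). Fallback: the coupling is moved to the ketone oxidation level with a sulfone-stabilised allyl anion acylated by the lactone. It sets out from chloride 32 and lactone 21. PhSO2Na (DMF, rt) converts 32 into the (Z)-allyl phenyl sulfone F7. Deprotonation (n-BuLi, THF, −78 °C) and addition of 21 acylate the sulfonyl-bearing carbon; the liberated alkoxide deprotonates the product and prevents a second addition, giving the hydroxy β-keto sulfone F8. SmI2 (THF/MeOH, −78 °C) removes the sulfonyl group with kinetic α-protonation to give the β,γ-unsaturated hydroxy ketone F9. Dess–Martin oxidation of its allylic alcohol comes back to the route at diketone 36.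

## Further compounds

F1 | step 6 | (4aS,7aS)-4a,7a-dimethylhexahydrocyclopenta[c]pyran-3(1H)-one | O=C1C[C@]2(C)CCC[C@]2(C)CO1
F2 | step 6 | methyl 2-[(1S,2S)-2-(hydroxymethyl)-1,2-dimethylcyclopentyl]acetate | COC(=O)C[C@]1(C)CCC[C@]1(C)CO
F3 | step 17 | 2-{2,5-bis[(tert-butyldimethylsilyl)oxy]-3-methylphenyl}ethan-1-ol | OCCc1cc(O[Si](C)(C)C(C)(C)C)cc(C)c1O[Si](C)(C)C(C)(C)C
F4 | step 17 | 1,4-bis[(tert-butyldimethylsilyl)oxy]-2-(2-iodoethyl)-6-methylbenzene | ICCc1cc(O[Si](C)(C)C(C)(C)C)cc(C)c1O[Si](C)(C)C(C)(C)C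
F5 | step 17 | (2-{2,5-bis[(tert-butyldimethylsilyl)oxy]-3-methylphenyl}ethyl)triphenylphosphonium iodide | [I-].C(Cc1cc(O[Si](C)(C)C(C)(C)C)cc(C)c1O[Si](C)(C)C(C)(C)C)[P+](c1ccccc1)(c1ccccc1)c1ccccc1
F6 | step 17 | 2-{[(2Z)-4-{2,5-bis[(tert-butyldimethylsilyl)oxy]-3-methylphenyl}-2-methylbut-2-en-1-yl]oxy}tetrahydro-2H-pyran | C/C(=C/Cc1cc(O[Si](C)(C)C(C)(C)C)cc(C)c1O[Si](C)(C)C(C)(C)C)COC1CCCCO1
F7 | step 20 | [(2Z)-4-{2,5-bis[(tert-butyldimethylsilyl)oxy]-3-methylphenyl}-2-methylbut-2-en-1-yl] phenyl sulfone | C/C(=C/Cc1cc(O[Si](C)(C)C(C)(C)C)cc(C)c1O[Si](C)(C)C(C)(C)C)CS(=O)(=O)c1ccccc1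
F8 | step 20 | (4Z)-6-{2,5-bis[(tert-butyldimethylsilyl)oxy]-3-methylphenyl}-1-{(1S,2S)-2-[(2E)-1-hydroxy-4-methyl-4-(triethylsilyloxy)pent-2-en-1-yl]-1,2-dimethylcyclopentyl}-4-methyl-3-(phenylsulfonyl)hex-4-en-2-one | C/C(=C/Cc1cc(O[Si](C)(C)C(C)(C)C)cc(C)c1O[Si](C)(C)C(C)(C)C)C(C(=O)C[C@]1(C)CCC[C@]1(C)C(O)/C=C/C(C)(C)O[Si](CC)(CC)CC)S(=O)(=O)c1ccccc1
F9 | step 20 | (4Z)-6-{2,5-bis[(tert-butyldimethylsilyl)oxy]-3-methylphenyl}-1-{(1S,2S)-2-[(2E)-1-hydroxy-4-methyl-4-(triethylsilyloxy)pent-2-en-1-yl]-1,2-dimethylcyclopentyl}-4-methylhex-4-en-2-one | C/C(=C/Cc1cc(O[Si](C)(C)C(C)(C)C)cc(C)c1O[Si](C)(C)C(C)(C)C)CC(=O)C[C@]1(C)CCC[C@]1(C)C(O)/C=C/C(C)(C)O[Si](CC)(CC)CC
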